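The earlier runs and the new flask were generated by integration from invented constants, noise included.

Alder is Sunday's flask with a little less nucleophile: 0.900 equivalents on the electrophile against 0.950.

| flask | electrophile | nucleophile | remark | time |
|---|---|---|---|---|
| Saturday's | 0.40 M | 0.25 M | run made earlier |  |
| Sunday's | 0.40 M | 0.38 M | run made earlier |  |
| alder | 0.40 M | 0.360 M |  | 2.5 d |
| cedar | 0.40 M | 0.470 M |  | 2.5 d |

| run | time / h | electrophile / % | product / % |
|---|---|---|---|
| Saturday's | 2.50 | 84.4 | 16.6 |
| Saturday's | 4.00 | 78.5 | 20.2 |
| Saturday's | 6.00 | 75.5 | 25.2 |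
| Saturday's | 8.00 | 72.9 | 27.5 |
| Saturday's | 12.0 | 69.8 | 29.8 |
| Saturday's | 20.0 | 67.4 | 33.5 |
| Saturday's | 30.0 | 67.2 | 32.8 |
| Sunday's | 4.00 | 70.3 | 30.5 |
| Sunday's | 8.00 | 61.0 | 39.8 |
| Sunday's | 12.0 | 56.9 | 43.7 |
| Sunday's | 15.0 | 54.2 | 45.2 |
| Sunday's | 20.0 | 53.0 | 46.1 |
| Sunday's | 25.0 | 53.9 | 47.2 |
| Sunday's | 30.0 | 53.1 | 47.6 |

(readings scatter by 0.5 percentage points)

- the analysis behind the earlier runs scatters by 0.5 percentage points, standard deviation

- part of the electrophile that has reacted at the end, alder
- part of the electrophile that has reacted at the end, cedar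
- what raising the concentration of nucleophile from its lowest to its highest value here does to the part of the electrophile that has reacted (changes below 5 percentage points count as none) (no change / it rises / it falls)

Sunday's run levels off by 20.0 h, and alder gets 2.5 d, so I expect alder's end to follow its charge, not the clock. Sunday's run stops with 46.7% of the electrophile reacted, Saturday's with 32.7% from 0.625 equivalents. Electrophile remains in both, so I read the nucleophile as the limiting reagent.

Dividing equivalents charged by the fraction reacted at the plateau gives 2.04 for Sunday's run and 1.91 for Saturday's. This is the nucleophile cost: equivalents spent per electrophile turned. It drifts a little, so I freeze Sunday's value, from the nearer charge.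

Alder then reaches 44.2%, below Sunday's run in the ratio of their charges. Cedar reaches 57.7%. That rise of 14 percentage points passes the margin.

The forecast gives 44.8% (43.5% to 46%) for alder and 55% (52.5% to 57%) for cedar, and says it rises. Its ground is “A reaction that simply dies fits better.” My alder lies just above its low end, but my cedar stands above its range.

The flasks give 45.1% for alder and 56.9% for cedar. As the nucleophile goes from alder's charge to cedar's, the part of the electrophile reacted answers: it rises, by 12 points. Cedar stands 0.10 points under the top of the forecast's range.

    electrophile + nucleophile ⇌ acid set free + product (K = 1.20, k = 0.400 M⁻¹ h⁻¹)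
    nucleophile + acid set free ⇌ protonated nucleophile, settled at all times (K = 290 M⁻¹)
    nucleophile ⇌ dormant form (K = 0.460, k = 0.00730 h⁻¹)
    2 electrophile → homo dimer (k = 6.20 × 10⁻⁵ M⁻¹ h⁻¹)

In cedar the electrophile's forward half-life in the first step is 0.30 d at 0.104 d, short against 2.5 d. Ten times as long still reads 57.4%, and cedar's own cost reads 2.07. For the neighbour of cedar charged with 1.6 M of electrophile, 0.294 equivalents at the frozen cost give 14.4%. The computed flask gives 17.1%.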